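**Plan**

- Retrosynthesis cuts three bonds of ring C (the pyran-4-one O1–C2–C3–C4–C4a–C8a) at once: C4a–C4, C4–C3 and O1–C2. This gives 2-iodo-3,4-dimethoxyphenol (ring A with O1), carbon monoxide (C4 and its oxygen) and 3-ethynyl-1,2,4,5-tetramethoxybenzene (C3, C2 and ring B).
- Enabling feature: C4 is a lone carbonyl carbon between aryl carbon C4a and C3, the C2=C3 unit is at the alkyne oxidation level, and O1 sits on ring A ortho to C4a. Ring C is therefore an o-iodophenol + CO + arylacetylene with no later redox adjustment.
- Both aryl partners come from directed ortho-metalation at a C–H flanked by two oxygen groups: C4a (between O1 and the 5-OMe) and C1' (the only kind of C–H in 1,2,4,5-tetramethoxybenzene).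
- Forward: the ring A iodophenol (3 steps) and the ring B alkyne (2 steps) are made separately; ring C is formed last by a three-component Pd-catalysed carbonylative annulation.
- Stereochemistry: none to set (see remark).

Key step: step 6

Remark: the target has no stereocentre, and the C2–C1' axis is not stereogenic because ring B is symmetric about it; the compound is achiral, so "single enantiomer" is taken to mean the compound as drawn.

**Route**

Step 1
Reactants: 1 3,4-dimethoxyphenol
Product: 2 1,2-dimethoxy-4-(methoxymethoxy)benzene
Conditions: MOMCl, i-Pr2NEt, CH2Cl2, 0 °C → rt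
Reagents that add atoms: chloromethyl methyl ether, COCCl
Why: O-alkylation of the phenol by the α-chloro ether (Williamson-type, via the oxocarbenium ion) should install the MOM acetal, which serves as protecting group and as metalation director.

Step 2
Reactants: 2 1,2-dimethoxy-4-(methoxymethoxy)benzene
Product: 4 2-iodo-3,4-dimethoxy-1-(methoxymethoxy)benzene, via aryllithium 3 (not isolated)
Conditions: n-BuLi, THF, 0 °C → rt; then I2, THF, −78 °C → rt
Reagents that add atoms: iodine, II
Why: Directed ortho-metalation should occur at the one C–H flanked by two coordinating oxygen groups (OMOM and the adjacent OMe), and the aryllithium is then iodinated by I2.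

Step 3
Reactants: 4 2-iodo-3,4-dimethoxy-1-(methoxymethoxy)benzene
Product: 5 2-iodo-3,4-dimethoxyphenol
Conditions: HCl (2 M in MeOH), rt
Reagents that add atoms: none
Why: Acid-catalysed acetal exchange with methanol should free the phenol while the aryl methyl ethers and the C–I bond remain untouched.

Step 4
Reactants: 6 1,2,4,5-tetramethoxybenzene
Product: 8 2,3,5,6-tetramethoxybenzaldehyde, via aryllithium 7 (not isolated)
Conditions: n-BuLi, TMEDA, THF, 0 °C → rt; then DMF, 0 °C → rt; aq. HCl work-up
Reagents that add atoms: N,N-dimethylformamide, CN(C)C=O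
Why: Directed ortho-metalation of an arene whose two C–H bonds are equivalent and each flanked by two OMe groups can give only one monolithio species, which DMF formylates (Bouveault-type formylation).

Step 5
Reactants: 8 2,3,5,6-tetramethoxybenzaldehyde
Product: 9 3-ethynyl-1,2,4,5-tetramethoxybenzene
Conditions: dimethyl (1-diazo-2-oxopropyl)phosphonate, K2CO3, MeOH, rt
Reagents that add atoms: dimethyl (1-diazo-2-oxopropyl)phosphonate, CC(=O)C(=[N+]=[N-])P(=O)(OC)OC
Why: Seyferth–Gilbert homologation in the Ohira–Bestmann variant should convert the non-enolisable aryl aldehyde into the terminal alkyne under mild base, by olefination with the diazomethylphosphonate anion, loss of N2 and 1,2-shift.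

Step 6
Reactants: 5 2-iodo-3,4-dimethoxyphenol; 9 3-ethynyl-1,2,4,5-tetramethoxybenzene; 10 carbon monoxide
Product: 13 5,6,2',3',5',6'-hexamethoxyflavone, via ynone 11 (not isolated), via enaminone 12 (not isolated)
Conditions: PdCl2(dppf) (5 mol %), CO (20 bar), Et2NH, 120 °C
Reagents that add atoms: none
Why: Pd(0) adds oxidatively to the C–I bond of 5, CO inserts to give an aroylpalladium(II) species, and amine-assisted alkynylation by 9 with reductive elimination forms the C4a–C4 and C4–C3 bonds of ynone 11. Diethylamine then adds to the ynone to give enaminone 12, and the neighbouring phenol oxygen displaces the amine by addition–elimination at C2, forming the O1–C2 bond. The closest known reaction type is the palladium-catalysed carbonylative Sonogashira annulation of o-iodophenols with terminal arylacetylenes in a secondary amine, which gives flavones. Ring C closes in the 6-endo mode (6-endo-dig with respect to the ynone, realised as a 6-endo-trig addition–elimination on the enaminone), and no stereocentre is formed. The step needs CO insertion to precede alkynylation, which the electron-rich, doubly ortho-substituted arylpalladium should favour under CO pressure without copper, and it needs 6-endo over 5-exo closure (aurone), which the amine-adduct pathway secures. The regiochemistry of ring A is fixed beforehand, because the iodine in 5 sits on the carbon between the hydroxyl and the adjacent methoxy group.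

**Compound list**

1 | 3,4-dimethoxyphenol | COc1ccc(O)cc1OC | starting material
2 | 1,2-dimethoxy-4-(methoxymethoxy)benzene | COCOc1ccc(OC)c(OC)c1 | intermediate
3 | [2,3-dimethoxy-6-(methoxymethoxy)phenyl]lithium | COCOc1ccc(OC)c(OC)c1[Li] | intermediate (not isolated)
4 | 2-iodo-3,4-dimethoxy-1-(methoxymethoxy)benzene | COCOc1ccc(OC)c(OC)c1I | intermediate
5 | 2-iodo-3,4-dimethoxyphenol | COc1ccc(O)c(I)c1OC | intermediate
6 | 1,2,4,5-tetramethoxybenzene | COc1cc(OC)c(OC)cc1OC | starting material
7 | (2,3,5,6-tetramethoxyphenyl)lithium | COc1cc(OC)c(OC)c([Li])c1OC | intermediate (not isolated)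
8 | 2,3,5,6-tetramethoxybenzaldehyde | COc1cc(OC)c(OC)c(C=O)c1OC | intermediate
9 | 3-ethynyl-1,2,4,5-tetramethoxybenzene | COc1cc(OC)c(OC)c(C#C)c1OC | intermediate
10 | carbon monoxide | [C-]#[O+] | starting material
11 | 1-(6-hydroxy-2,3-dimethoxyphenyl)-3-(2,3,5,6-tetramethoxyphenyl)prop-2-yn-1-one | COc1ccc(O)c(C(=O)C#Cc2c(OC)c(OC)cc(OC)c2OC)c1OC | intermediate (not isolated)
12 | (E)-3-(diethylamino)-1-(6-hydroxy-2,3-dimethoxyphenyl)-3-(2,3,5,6-tetramethoxyphenyl)prop-2-en-1-one (drawn as E; either geometry can cyclise) | CCN(CC)/C(=C/C(=O)c1c(O)ccc(OC)c1OC)c1c(OC)c(OC)cc(OC)c1OC | intermediate (not isolated)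
13 | 5,6,2',3',5',6'-hexamethoxyflavone | COc1cc(OC)c(OC)c(-c2cc(=O)c3c(OC)c(OC)ccc3o2)c1OC | target

**Summary**

Total step count: 6. Longest linear sequence: 4 steps (steps 1, 2, 3 and 6).

**Steps most likely to fail**

Step 6. The aryl- or aroylpalladium intermediate may be diverted: alkynylation before CO insertion followed by cyclisation to a benzofuran, capture of the aroylpalladium by diethylamine (aminocarbonylation), or reductive loss of iodine from the hindered, electron-rich aryl iodide.
Fallback, setting out from 2 and 8 and returning at 13: 2 is lithiated as in step 2 (via 3) and acylated with N-methoxy-N-methylacetamide to give 1-[2,3-dimethoxy-6-(methoxymethoxy)phenyl]ethan-1-one F1. HCl in MeOH removes the MOM group to give 1-(6-hydroxy-2,3-dimethoxyphenyl)ethan-1-one F2. Claisen–Schmidt condensation of this ketone with aldehyde 8 (KOH, EtOH, rt) should give (E)-1-(6-hydroxy-2,3-dimethoxyphenyl)-3-(2,3,5,6-tetramethoxyphenyl)prop-2-en-1-one F3. Oxidative cyclisation of this 2'-hydroxychalcone with catalytic I2 in DMSO at 130 °C should give 13. Alkyne 9 is not needed on this path.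

Step 5. Addition of the diazophosphonate anion to the doubly ortho-substituted, electron-rich carbonyl group may be slow, so that base-induced decomposition of the reagent outruns the homologation.
Fallback, setting out from 6 and returning at 9: 6 is lithiated as in step 4 (via 7) and quenched with I2 to give 3-iodo-1,2,4,5-tetramethoxybenzene F4. Sonogashira coupling with ethynyltrimethylsilane (PdCl2(PPh3)2, CuI, Et3N, THF, 60 °C) should give trimethyl[(2,3,5,6-tetramethoxyphenyl)ethynyl]silane F5. Desilylation with K2CO3 in MeOH should give 9.

Step 2. Metalation may not be confined to the position between the two oxygen groups (competing deprotonation at the other ring positions) or may be incomplete, giving regioisomeric iodides that are hard to separate.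
Fallback, setting out from 1 and returning at 5: 1 is carbamoylated with N,N-diethylcarbamoyl chloride (K2CO3, MeCN, reflux) to give 3,4-dimethoxyphenyl diethylcarbamate F6. The O-carbamate, a stronger director than the MOM acetal, is lithiated under kinetic control (s-BuLi, TMEDA, THF, −78 °C) between the carbamate and the adjacent OMe and quenched with I2 at −78 °C (no warming before the quench, to avoid anionic ortho-Fries rearrangement) to give 2-iodo-3,4-dimethoxyphenyl diethylcarbamate F7. Hydrolysis with NaOH in aqueous EtOH at reflux, then acidification, should give 5.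

Further compounds
F1 | step 6 | 1-[2,3-dimethoxy-6-(methoxymethoxy)phenyl]ethan-1-one | CC(=O)c1c(OCOC)ccc(OC)c1OC
F2 | step 6 | 1-(6-hydroxy-2,3-dimethoxyphenyl)ethan-1-one | CC(=O)c1c(O)ccc(OC)c1OC
F3 | step 6 | (E)-1-(6-hydroxy-2,3-dimethoxyphenyl)-3-(2,3,5,6-tetramethoxyphenyl)prop-2-en-1-one | COc1ccc(O)c(C(=O)/C=C/c2c(OC)c(OC)cc(OC)c2OC)c1OC
F4 | step 5 | 3-iodo-1,2,4,5-tetramethoxybenzene | COc1cc(OC)c(OC)c(I)c1OC
F5 | step 5 | trimethyl[(2,3,5,6-tetramethoxyphenyl)ethynyl]silane | COc1cc(OC)c(OC)c(C#C[Si](C)(C)C)c1OC
F6 | step 2 | 3,4-dimethoxyphenyl diethylcarbamate | CCN(CC)C(=O)Oc1ccc(OC)c(OC)c1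
F7 | step 2 | 2-iodo-3,4-dimethoxyphenyl diethylcarbamate | CCN(CC)C(=O)Oc1ccc(OC)c(OC)c1I
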